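A direct plan would set both stereocentres by auxiliary-controlled benzylation: the succinyl bis-imide A1 of (R)-4-benzyl-1,3-oxazolidin-2-one would be doubly deprotonated and benzylated in one flask by bromide A2, then by its regioisomer A3, to give A4; auxiliary removal, benzoylation and hydrogenolysis would follow.
Weakest would be: (a) this one-pot hetero-dibenzylation, which would have to break the symmetry of a dianion with two equally reactive bromides, would leave both stereocentres to an untested facial model and would give by-products differing only by an OMe/OBn exchange;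
(b) the two PBr3 brominations, two steps that would only make labile electron-rich benzyl bromides;
(c) attachment and hydride removal of two auxiliaries, two steps without skeletal gain, the removal on a hindered bis-imide that would hold all the material.

**Plan of the new route**

The retrosynthesis cuts the central C2–C3 bond, not a benzylic bond: C1 is read as a carboxyl carbon and C4 as an alkene carbon, so the diol becomes the 2,3-bis(arylmethyl)hex-4-enoic acid 12, the Ireland–Claisen product of allylic ester 8.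
Feature used: the adjacent CH carbons C2 and C3 each carry one CH2O arm and one arylmethyl arm, which is a masked γ,δ-unsaturated acid; the isovanillyl ring rides on the acyl half of 8 and the vanillyl ring on its allyl half, so the two arenes are told apart from the start.
8 comes from eugenol, (R)-but-3-en-2-ol and dihydroisoferulic acid by cross-metathesis and esterification; its one purchased stereocentre is relayed to C3 and the chair fixes C2 relative to it.
Both arenes are bought; the only ring made is a temporary γ-lactone (15) after the key step, which keeps C2 epimerisable toward the wanted trans arrangement before hydride opens it.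
No benzyl halide, no auxiliary and no enolate alkylation occur.

Key step: step 5

Remark: the target SMILES corresponds to the (2R,3R) configuration, the one obtained by hydride opening of a trans-(3R,4R)-3,4-bis(arylmethyl)oxolan-2-one; TIPS stands for triisopropylsilyl, tri(propan-2-yl)silyl.

Step 1
Reactants: 1 eugenol, 2-methoxy-4-(prop-2-en-1-yl)phenol
Product: 2 [2-methoxy-4-(prop-2-en-1-yl)phenoxy]tri(propan-2-yl)silane (O-TIPS-eugenol)
Conditions: TIPSCl (1.1 equiv), imidazole (2.2 equiv), DMF, rt
Reagents that add atoms: chlorotri(propan-2-yl)silane, CC(C)[Si](Cl)(C(C)C)C(C)C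
Why: Imidazole-mediated O-silylation of the phenol (silyl ether formation) installs a bulky aryl TIPS ether that should withstand amide base, borohydride and ozone and can be removed at the end by fluoride without touching benzoates; no stereocentre is involved.

Step 2
Reactants: 2 [2-methoxy-4-(prop-2-en-1-yl)phenoxy]tri(propan-2-yl)silane; 3 (2R)-but-3-en-2-ol
Product: 4 (2R,3E)-5-[3-methoxy-4-(triisopropylsilyloxy)phenyl]pent-3-en-2-ol
Conditions: 3 (3 equiv), second-generation Grubbs catalyst (H2IMes)(PCy3)Cl2Ru=CHPh (3 mol %), 1,4-benzoquinone (10 mol %), CH2Cl2, 40 °C; chromatography to the pure E isomer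
Reagents that add atoms: none
Why: Olefin cross-metathesis between a terminal allylarene and a slowly homodimerising secondary allylic alcohol should give the (E)-1,2-disubstituted alkene with loss of ethene, while the purchased carbinol stereocentre is not part of any reacting bond.

Step 3
Reactants: 5 3-(3-hydroxy-4-methoxyphenyl)propanoic acid (dihydroisoferulic acid)
Product: 7 3-[4-methoxy-3-(triisopropylsilyloxy)phenyl]propanoic acid, via bis-silylated ester 6 (not isolated)
Conditions: TIPSCl (2.3 equiv), imidazole (5 equiv), DMF, rt; then K2CO3 (1.2 equiv), MeOH–THF–H2O, 0 °C, 30 min; 1 M HCl to pH 3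
Reagents that add atoms: chlorotri(propan-2-yl)silane, CC(C)[Si](Cl)(C(C)C)C(C)C
Why: Both acidic OH groups are silylated and the far more labile silyl ester is then cleaved selectively by cold carbonate methanolysis (silyl ester solvolysis), which should leave the hindered aryl TIPS ether in place; no stereocentre is involved.

Step 4
Reactants: 4 (2R,3E)-5-[3-methoxy-4-(triisopropylsilyloxy)phenyl]pent-3-en-2-ol; 7 3-[4-methoxy-3-(triisopropylsilyloxy)phenyl]propanoic acid
Product: 8 (2R,3E)-5-[3-methoxy-4-(triisopropylsilyloxy)phenyl]pent-3-en-2-yl 3-[4-methoxy-3-(triisopropylsilyloxy)phenyl]propanoate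
Conditions: DCC (1.1 equiv), DMAP (0.1 equiv), CH2Cl2, 0 °C → rt
Reagents that add atoms: none
Why: Steglich esterification (carbodiimide activation, DMAP acyl transfer) acylates the secondary allylic alcohol at oxygen without breaking its C–O bond, so the (R) configuration is retained.

Step 5
Reactants: 8 (2R,3E)-5-[3-methoxy-4-(triisopropylsilyloxy)phenyl]pent-3-en-2-yl 3-[4-methoxy-3-(triisopropylsilyloxy)phenyl]propanoate
Product: 12 (2R,3S,4E)-2-[4-methoxy-3-(triisopropylsilyloxy)benzyl]-3-[3-methoxy-4-(triisopropylsilyloxy)benzyl]hex-4-enoic acid, via lithium enolate 9 (not isolated), via (Z)-trimethylsilyl ketene acetal 10 (not isolated), via trimethylsilyl ester 11 (not isolated)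
Conditions: LDA (1.2 equiv), THF–DMPU (3:1), −78 °C; 8, 30 min; Me3SiCl (1.5 equiv), −78 °C → rt, then 50 °C, 3 h; 1 M HCl, THF, rt
Reagents that add atoms: lithium diisopropylamide, [Li]N(C(C)C)C(C)C (supplies only the Li of 9; no atom of 12); chlorotrimethylsilane, C[Si](C)(C)Cl (supplies only the SiMe3 of 10 and 11; no atom of 12)
Why: Deprotonation in THF–DMPU, where the open transition state places the C2 arylmethyl group cis to OLi, and O-silylation should give the (Z)-silyl ketene acetal 10, which on warming undergoes the Ireland–Claisen [3,3]-sigmatropic shift through a chair transition state, breaking the carbinol C–O bond and forming C2–C3; the closest known reaction type is the ester enolate Claisen rearrangement of (E)-configured secondary allylic esters with 1,3-chirality transfer. No ring is closed, the six-membered array being only the transition state. C3 is controlled by the carbinol centre: with its methyl group pseudo-equatorial, the (R)-configured C–O bond lies on one face of the (E)-alkene and the new bond must form on that face, which gives 3S and an (E)-propenyl group. C2 is controlled by the ketene acetal geometry: the arylmethyl group trans to the allylic oxygen is pseudo-equatorial, and the chair then gives the 2,3-syn acid with 2R. The step needs one enolate geometry and chair over boat; the dipolar cosolvent should secure the first and the all-equatorial acyclic chair the second. An error at C2 alone stays correctable, since C2 becomes the enolisable α-carbon of lactone 15.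

Step 6
Reactants: 12 (2R,3S,4E)-2-[4-methoxy-3-(triisopropylsilyloxy)benzyl]-3-[3-methoxy-4-(triisopropylsilyloxy)benzyl]hex-4-enoic acid
Product: 15 (3R,4R)-3-[4-methoxy-3-(triisopropylsilyloxy)benzyl]-4-[3-methoxy-4-(triisopropylsilyloxy)benzyl]oxolan-2-one, via aldehyde acid 13 (not isolated), via hydroxy acid 14 (not isolated)
Conditions: O3, CH2Cl2–MeOH (3:1), −78 °C (Sudan Red 7B end point); NaBH4 (5 equiv), −78 → 0 °C; then 2 M HCl, THF, rt
Reagents that add atoms: ozone, [O-][O+]=O
Why: Ozonolysis should cleave the only alkene much faster than the arenes, borohydride reduces the peroxidic and aldehyde intermediates to the γ-hydroxy acid while the aldehyde is still cold, and acid closes the five-membered lactone (γ-lactonisation), with no bond to either stereocentre broken.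

Step 7
Reactants: 15 (3R,4R)-3-[4-methoxy-3-(triisopropylsilyloxy)benzyl]-4-[3-methoxy-4-(triisopropylsilyloxy)benzyl]oxolan-2-one
Product: 16 (2R,3R)-2-[4-methoxy-3-(triisopropylsilyloxy)benzyl]-3-[3-methoxy-4-(triisopropylsilyloxy)benzyl]butane-1,4-diol
Conditions: LiBH4 (3 equiv), THF, 0 °C → rt; aq NH4Cl
Reagents that add atoms: none
Why: Borohydride reduction of a γ-lactone to the 1,4-diol breaks only the acyl C–O bond, leaves both stereocentres untouched and is tolerated by aryl silyl ethers.

Step 8
Reactants: 16 (2R,3R)-2-[4-methoxy-3-(triisopropylsilyloxy)benzyl]-3-[3-methoxy-4-(triisopropylsilyloxy)benzyl]butane-1,4-diol; 17 benzoyl chloride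
Product: 18 (2R,3R)-2-[4-methoxy-3-(triisopropylsilyloxy)benzyl]-3-[3-methoxy-4-(triisopropylsilyloxy)benzyl]butane-1,4-diyl dibenzoate
Conditions: 17 (2.5 equiv), Et3N (4 equiv), DMAP (0.1 equiv), CH2Cl2, 0 °C → rt
Reagents that add atoms: none
Why: DMAP-catalysed O-acylation of the two primary alcohols (nucleophilic-catalysis esterification) benzoylates only the diol, because both phenols are masked as TIPS ethers and no stereocentre is touched.

Step 9
Reactants: 18 (2R,3R)-2-[4-methoxy-3-(triisopropylsilyloxy)benzyl]-3-[3-methoxy-4-(triisopropylsilyloxy)benzyl]butane-1,4-diyl dibenzoate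
Product: 19 (2R,3R)-2-(3-hydroxy-4-methoxybenzyl)-3-(4-hydroxy-3-methoxybenzyl)butane-1,4-diyl dibenzoate (CNP0306197.1)
Conditions: Bu4NF (2.2 equiv), AcOH (2.5 equiv), THF, 0 °C
Reagents that add atoms: none
Why: Fluoride-induced cleavage of the aryl silyl ethers (Si–F bond formation) is fast at 0 °C, and the acetic acid buffer keeps the phenols protonated so that the alkyl benzoates should be neither cleaved nor transferred; the stereocentres are remote.

## Compound list

1 | eugenol, 2-methoxy-4-(prop-2-en-1-yl)phenol | C=CCc1ccc(O)c(OC)c1 | starting material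
2 | [2-methoxy-4-(prop-2-en-1-yl)phenoxy]tri(propan-2-yl)silane | C=CCc1ccc(O[Si](C(C)C)(C(C)C)C(C)C)c(OC)c1 | intermediate
3 | (2R)-but-3-en-2-ol | C[C@@H](O)C=C | starting material
4 | (2R,3E)-5-[3-methoxy-4-(triisopropylsilyloxy)phenyl]pent-3-en-2-ol | C[C@@H](O)/C=C/Cc1ccc(O[Si](C(C)C)(C(C)C)C(C)C)c(OC)c1 | intermediate
5 | 3-(3-hydroxy-4-methoxyphenyl)propanoic acid | COc1ccc(CCC(=O)O)cc1O | starting material
6 | triisopropylsilyl 3-[4-methoxy-3-(triisopropylsilyloxy)phenyl]propanoate | COc1ccc(CCC(=O)O[Si](C(C)C)(C(C)C)C(C)C)cc1O[Si](C(C)C)(C(C)C)C(C)C | intermediate (not isolated)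
7 | 3-[4-methoxy-3-(triisopropylsilyloxy)phenyl]propanoic acid | COc1ccc(CCC(=O)O)cc1O[Si](C(C)C)(C(C)C)C(C)C | intermediate
8 | (2R,3E)-5-[3-methoxy-4-(triisopropylsilyloxy)phenyl]pent-3-en-2-yl 3-[4-methoxy-3-(triisopropylsilyloxy)phenyl]propanoate | COc1ccc(CCC(=O)O[C@H](C)/C=C/Cc2ccc(O[Si](C(C)C)(C(C)C)C(C)C)c(OC)c2)cc1O[Si](C(C)C)(C(C)C)C(C)C | intermediate
9 | lithium enolate of 8 with the C2 arylmethyl group cis to OLi | COc1ccc(C/C=C(\O[Li])O[C@H](C)/C=C/Cc2ccc(O[Si](C(C)C)(C(C)C)C(C)C)c(OC)c2)cc1O[Si](C(C)C)(C(C)C)C(C)C | intermediate (not isolated)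
10 | (Z)-O-trimethylsilyl ketene acetal of 8 | COc1ccc(C/C=C(\O[Si](C)(C)C)O[C@H](C)/C=C/Cc2ccc(O[Si](C(C)C)(C(C)C)C(C)C)c(OC)c2)cc1O[Si](C(C)C)(C(C)C)C(C)C | intermediate (not isolated)
11 | trimethylsilyl (2R,3S,4E)-2-[4-methoxy-3-(triisopropylsilyloxy)benzyl]-3-[3-methoxy-4-(triisopropylsilyloxy)benzyl]hex-4-enoate | COc1ccc(C[C@@H](C(=O)O[Si](C)(C)C)[C@H](/C=C/C)Cc2ccc(O[Si](C(C)C)(C(C)C)C(C)C)c(OC)c2)cc1O[Si](C(C)C)(C(C)C)C(C)C | intermediate (not isolated)
12 | (2R,3S,4E)-2-[4-methoxy-3-(triisopropylsilyloxy)benzyl]-3-[3-methoxy-4-(triisopropylsilyloxy)benzyl]hex-4-enoic acid | COc1ccc(C[C@@H](C(=O)O)[C@H](/C=C/C)Cc2ccc(O[Si](C(C)C)(C(C)C)C(C)C)c(OC)c2)cc1O[Si](C(C)C)(C(C)C)C(C)C | intermediate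
13 | (2R,3R)-2-[4-methoxy-3-(triisopropylsilyloxy)benzyl]-3-[3-methoxy-4-(triisopropylsilyloxy)benzyl]-4-oxobutanoic acid | COc1ccc(C[C@@H](C(=O)O)[C@H](C=O)Cc2ccc(O[Si](C(C)C)(C(C)C)C(C)C)c(OC)c2)cc1O[Si](C(C)C)(C(C)C)C(C)C | intermediate (not isolated)
14 | (2R,3R)-4-hydroxy-2-[4-methoxy-3-(triisopropylsilyloxy)benzyl]-3-[3-methoxy-4-(triisopropylsilyloxy)benzyl]butanoic acid | COc1ccc(C[C@@H](C(=O)O)[C@H](CO)Cc2ccc(O[Si](C(C)C)(C(C)C)C(C)C)c(OC)c2)cc1O[Si](C(C)C)(C(C)C)C(C)C | intermediate (not isolated)
15 | (3R,4R)-3-[4-methoxy-3-(triisopropylsilyloxy)benzyl]-4-[3-methoxy-4-(triisopropylsilyloxy)benzyl]oxolan-2-one | COc1ccc(C[C@@H](C(=O)OC2)[C@H]2Cc3ccc(O[Si](C(C)C)(C(C)C)C(C)C)c(OC)c3)cc1O[Si](C(C)C)(C(C)C)C(C)C | intermediate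
16 | (2R,3R)-2-[4-methoxy-3-(triisopropylsilyloxy)benzyl]-3-[3-methoxy-4-(triisopropylsilyloxy)benzyl]butane-1,4-diol | COc1ccc(C[C@@H](CO)[C@H](CO)Cc2ccc(O[Si](C(C)C)(C(C)C)C(C)C)c(OC)c2)cc1O[Si](C(C)C)(C(C)C)C(C)C | intermediate
17 | benzoyl chloride | O=C(Cl)c1ccccc1 | starting material
18 | (2R,3R)-2-[4-methoxy-3-(triisopropylsilyloxy)benzyl]-3-[3-methoxy-4-(triisopropylsilyloxy)benzyl]butane-1,4-diyl dibenzoate | COc1ccc(C[C@@H](COC(=O)c2ccccc2)[C@H](COC(=O)c2ccccc2)Cc2ccc(O[Si](C(C)C)(C(C)C)C(C)C)c(OC)c2)cc1O[Si](C(C)C)(C(C)C)C(C)C | intermediate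
19 | (2R,3R)-2-(3-hydroxy-4-methoxybenzyl)-3-(4-hydroxy-3-methoxybenzyl)butane-1,4-diyl dibenzoate (CNP0306197.1) | COc1ccc(C[C@@H](COC(=O)c2ccccc2)[C@H](COC(=O)c2ccccc2)Cc2ccc(O)c(OC)c2)cc1O | target

Total step count: 9. Longest linear sequence: 8 steps (steps 1, 2, 4, 5, 6, 7, 8, 9 from eugenol).

## Steps most likely to fail

**Step 5 (key step).** The process at risk is incomplete control of enolate geometry: some enolate with the C2 arylmethyl group trans to OLi would pass through the same chair to the C2 epimer. A chair with pseudo-axial methyl would, to a lesser degree, lower the enantiomeric purity at C3. The fallback sets out from 12 and comes back at 15. The acid would be taken on as obtained, together with its C2 epimer, (2S,3S,4E)-2-[4-methoxy-3-(triisopropylsilyloxy)benzyl]-3-[3-methoxy-4-(triisopropylsilyloxy)benzyl]hex-4-enoic acid F1. Under the conditions of step 6, F1 would pass through the aldehyde acid (2S,3R)-2-[4-methoxy-3-(triisopropylsilyloxy)benzyl]-3-[3-methoxy-4-(triisopropylsilyloxy)benzyl]-4-oxobutanoic acid F2 and the hydroxy acid (2S,3R)-4-hydroxy-2-[4-methoxy-3-(triisopropylsilyloxy)benzyl]-3-[3-methoxy-4-(triisopropylsilyloxy)benzyl]butanoic acid F3 to the cis-lactone (3S,4R)-3-[4-methoxy-3-(triisopropylsilyloxy)benzyl]-4-[3-methoxy-4-(triisopropylsilyloxy)benzyl]oxolan-2-one F4. The lactone mixture would then be heated with DBU in toluene at 80 °C, where reversible enolisation at C3 of the lactone (the former C2, the only acidic stereocentre) should drain F4 into the thermodynamically preferred trans-lactone 15. C4 of the lactone, which is set by chirality transfer and not by enolate geometry, is not touched, so the correction should yield more of 15 and not its enantiomer.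

**Step 2.** The process at risk is migration of the allylic double bond into conjugation with the arene and redox isomerisation of the allylic alcohol, both caused by ruthenium hydride species, together with incomplete E selectivity, which would later erode the configuration at C3. The fallback sets out from 2 and comes back at 4. Oxidative cleavage of 2 with OsO4 (cat.), NaIO4 and 2,6-lutidine in dioxane–water would give [3-methoxy-4-(triisopropylsilyloxy)phenyl]acetaldehyde F5. Wittig olefination of F5 with the stabilised ylide Ph3P=CHC(O)CH3 in CH2Cl2 would give (3E)-5-[3-methoxy-4-(triisopropylsilyloxy)phenyl]pent-3-en-2-one F6. Corey–Bakshi–Shibata reduction of F6 with the (S)-configured 2-methyl oxazaborolidine catalyst and catecholborane in toluene at −78 °C should then deliver the (R)-allylic alcohol 4.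

**Step 6.** The process at risk is over-oxidation of the two electron-rich arenes by ozone and epimerisation next to the aldehyde before it is reduced. The fallback sets out from 12 and comes back at 16, bypassing 15. The acid 12 would first be reduced with LiAlH4 in THF at 0 °C to (2R,3S,4E)-2-[4-methoxy-3-(triisopropylsilyloxy)benzyl]-3-[3-methoxy-4-(triisopropylsilyloxy)benzyl]hex-4-en-1-ol F7. Lemieux–Johnson cleavage (OsO4 cat., NaIO4, 2,6-lutidine, dioxane–water), which does not attack arenes, would give the lactol (3R,4R)-4-[4-methoxy-3-(triisopropylsilyloxy)benzyl]-3-[3-methoxy-4-(triisopropylsilyloxy)benzyl]oxolan-2-ol F8. NaBH4 in MeOH at 0 °C would reduce F8 directly to diol 16.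

## Further compounds

F1 | step 5 | (2S,3S,4E)-2-[4-methoxy-3-(triisopropylsilyloxy)benzyl]-3-[3-methoxy-4-(triisopropylsilyloxy)benzyl]hex-4-enoic acid | COc1ccc(C[C@H](C(=O)O)[C@H](/C=C/C)Cc2ccc(O[Si](C(C)C)(C(C)C)C(C)C)c(OC)c2)cc1O[Si](C(C)C)(C(C)C)C(C)C
F2 | step 5 | (2S,3R)-2-[4-methoxy-3-(triisopropylsilyloxy)benzyl]-3-[3-methoxy-4-(triisopropylsilyloxy)benzyl]-4-oxobutanoic acid | COc1ccc(C[C@H](C(=O)O)[C@H](C=O)Cc2ccc(O[Si](C(C)C)(C(C)C)C(C)C)c(OC)c2)cc1O[Si](C(C)C)(C(C)C)C(C)C
F3 | step 5 | (2S,3R)-4-hydroxy-2-[4-methoxy-3-(triisopropylsilyloxy)benzyl]-3-[3-methoxy-4-(triisopropylsilyloxy)benzyl]butanoic acid | COc1ccc(C[C@H](C(=O)O)[C@H](CO)Cc2ccc(O[Si](C(C)C)(C(C)C)C(C)C)c(OC)c2)cc1O[Si](C(C)C)(C(C)C)C(C)C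
F4 | step 5 | (3S,4R)-3-[4-methoxy-3-(triisopropylsilyloxy)benzyl]-4-[3-methoxy-4-(triisopropylsilyloxy)benzyl]oxolan-2-one | COc1ccc(C[C@H](C(=O)OC2)[C@H]2Cc3ccc(O[Si](C(C)C)(C(C)C)C(C)C)c(OC)c3)cc1O[Si](C(C)C)(C(C)C)C(C)C
F5 | step 2 | [3-methoxy-4-(triisopropylsilyloxy)phenyl]acetaldehyde | O=CCc1ccc(O[Si](C(C)C)(C(C)C)C(C)C)c(OC)c1
F6 | step 2 | (3E)-5-[3-methoxy-4-(triisopropylsilyloxy)phenyl]pent-3-en-2-one | CC(=O)/C=C/Cc1ccc(O[Si](C(C)C)(C(C)C)C(C)C)c(OC)c1
F7 | step 6 | (2R,3S,4E)-2-[4-methoxy-3-(triisopropylsilyloxy)benzyl]-3-[3-methoxy-4-(triisopropylsilyloxy)benzyl]hex-4-en-1-ol | COc1ccc(C[C@@H](CO)[C@H](/C=C/C)Cc2ccc(O[Si](C(C)C)(C(C)C)C(C)C)c(OC)c2)cc1O[Si](C(C)C)(C(C)C)C(C)C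
F8 | step 6 | (3R,4R)-4-[4-methoxy-3-(triisopropylsilyloxy)benzyl]-3-[3-methoxy-4-(triisopropylsilyloxy)benzyl]oxolan-2-ol | COc1ccc(C[C@@H](COC2O)[C@H]2Cc3ccc(O[Si](C(C)C)(C(C)C)C(C)C)c(OC)c3)cc1O[Si](C(C)C)(C(C)C)C(C)C
A1 | direct plan | 3,3'-butanedioylbis[(4R)-4-benzyl-1,3-oxazolidin-2-one] | O=C(CCC(=O)N1[C@H](Cc2ccccc2)COC1=O)N1[C@H](Cc2ccccc2)COC1=O
A2 | direct plan | 2-(benzyloxy)-4-(bromomethyl)-1-methoxybenzene | COc1ccc(CBr)cc1OCc1ccccc1
A3 | direct plan | 1-(benzyloxy)-4-(bromomethyl)-2-methoxybenzene | COc1cc(CBr)ccc1OCc1ccccc1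
A4 | direct plan | 3,3'-{(2R,3R)-2-[3-(benzyloxy)-4-methoxybenzyl]-3-[4-(benzyloxy)-3-methoxybenzyl]butanedioyl}bis[(4R)-4-benzyl-1,3-oxazolidin-2-one] | COc1ccc(C[C@@H](C(=O)N2[C@H](Cc3ccccc3)COC2=O)[C@H](C(=O)N2[C@H](Cc3ccccc3)COC2=O)Cc2ccc(OCc3ccccc3)c(OC)c2)cc1OCc1ccccc1
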